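The north run slows early and then stops rising: it reads 41% at 1.33 h, 47% at 2.50 h and 44% at 8.00 h, with a scatter of 1.5 percentage points.

all flasks: initiator 0.51 mM

| run | free monomer | protic impurity | remark | time |
|---|---|---|---|---|
| south-west | 0.12 M | 0.069 M | run made earlier |  |
| north | 0.24 M | 0.069 M | run made earlier |  |
| Saturday's | 0.23 M | 0.0690 M |  | 8.0 h |
| Friday's | 0.30 M | 0.0690 M |  | 8.0 h |

| run | time / h | monomer in chains / % |
|---|---|---|
| south-west | 0.667 | 32 |
| south-west | 1.00 | 38 |
| south-west | 1.33 | 39 |
| south-west | 2.50 | 40 |
| south-west | 3.00 | 40 |
| south-west | 5.00 | 39 |
| south-west | 8.00 | 45 |
| north | 0.417 | 27 |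
| north | 1.33 | 41 |
| north | 2.50 | 47 |
| north | 3.00 | 42 |
| north | 5.00 | 45 |
| north | 6.00 | 47 |
| north | 8.00 | 44 |

(scatter of a reading: 1.5 percentage points)

- the average divides the monomer in chains by the number of chains, living and dead together; two radicals that join make one chain
- the earlier runs were read with a standard deviation of 1.5 percentage points
- the earlier runs do not show the number of chains; that part of a forecast is a guess

1. which of the two ends with the longer chains by the average number of monomer units in a chain (living and dead chains, two that joined counted as one) ("neither" if they lie within 10%) (Saturday's / Friday's / neither)
2. average number of monomer units in a chain (living and dead chains, two that joined counted as one) at the end, Saturday's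
3. average number of monomer units in a chain (living and dead chains, two that joined counted as one) at the end, Friday's

Saturday's looks nearly the same as the north run, with equal initiator and impurity and free monomer at 0.23 M against 0.24 M. From 2.50 h on, the north run averages 45.0% of its charge in chains. The south-west run, with half the free monomer, averages 41.0% from 2.50 h on. These two read shares differ by 4 points, so you can give Saturday's, whose charge lies next to the north run's, the north run's share. Carrying the small rise with charge onward gives Friday's 47.0%.

The length still needs the number of chains, which the runs do not show. So follow one initiator: my guess is that it gives a pair of radicals and that these end in one chain. That makes the chain count, one chain for each initiator charged, 0.510 mM. Then: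

Saturday's: 45.0% × 0.23 M / 0.510 mM = 203 units

Friday's: 47.0% × 0.30 M / 0.510 mM = 276 units

The initiator charge is equal in both flasks, so my guess gives both the same count and cancels from the comparison, and by this reckoning Friday's is longer than Saturday's by more than the margin.

The forecast says Friday's, with 210 (170 to 350) for Saturday's and 285 (230 to 480) for Friday's, on chains numbering “about one per initiator”. My figures lie a little lower.

The flasks give 209 for Saturday's and 287 for Friday's, so Friday's ends longer.

    initiator → 2 initiating radical (k = 0.0427 min⁻¹)
    free monomer + initiating radical → growing radical + monomer in chains (k = 44800 M⁻¹ s⁻¹)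
    free monomer + growing radical → monomer in chains + growing radical, rate k3*[growing radical]*[free monomer] (k = 1.76 × 10⁵ M⁻¹ min⁻¹)
    2 growing radical → dead chain (k = 2.90 × 10⁷ M⁻¹ s⁻¹)
    protic impurity + free monomer → quenched substrate (k = 0.346 M⁻¹ min⁻¹)

At 8.00 h, Saturday's holds 0.510 mM of dead chain, matching the chain count, and 46.4% of its charge is in chains:

46.4% × 0.23 M / 0.510 mM = 209 units

The neighbouring flask is Saturday's with 0.58 M of free monomer and the same initiator. At the end it holds 53.7% of its charge in chains:

53.7% × 0.58 M / 0.510 mM = 611 units

Its chains average 611 units.

The data were generated by integration for substances that don't exist; noise was put on by code.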